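**Retrosynthetic overview**
- The last step only removes three MOM ethers from the fully protected flavanone.
- Key disconnection: the O1–C8a and C4–C4a bonds of ring C are cut together, giving a ring-A aryne (triple bond C4a≡C8a) and an (S)-β-silyloxy Weinreb amide that carries C2, C3, C4 and ring B.
- Enabling feature: in ring A, O1 (on C8a) and the acyl carbon C4 (on C4a) sit on neighbouring carbons; C4a has the oxygenated C5 beside it and C8a only C8–H. This is the pattern left by a 3-alkoxyaryne, and O1–C2–C3–C4 is an aldol pattern.
- The aryne precursor (a 2-silylaryl triflate) comes from phloroglucinol: prenyl is placed between two OMOM groups by directed metalation, then bromination, retro-Brook silyl shift and triflation. The amide comes from methyl vanillate by Claisen condensation and asymmetric transfer hydrogenation, which sets C2.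
- Ring order: rings A and B are bought as aromatics; ring C is the only ring formed, in the key step.

Key step: step 10

Remark: the target is read as the (2S)-flavanone (O1 > C1' > C3 > H); compounds 8 and 17 are written as the lithium and cesium salts present in the flask.

Step 1
Reactants: 1 phloroglucinol (benzene-1,3,5-triol)
Product: 2 3,5-bis(methoxymethoxy)phenol
Conditions: MOMCl (2.0 equiv), i-Pr2NEt, DMF, 0 °C to rt; chromatography
Reagents that add atoms: chloromethyl methyl ether, COCCl
Why: Williamson-type O-alkylation of a threefold-symmetric triphenol, where only the degree of alkylation must be controlled (mono- and tris-ethers are separable and recyclable); the remaining hydroxyl marks the oxygen later lost as triflate.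

Step 2
Reactants: 2 3,5-bis(methoxymethoxy)phenol
Product: 3 [3,5-bis(methoxymethoxy)phenoxy]triisopropylsilane
Conditions: TIPSCl, imidazole, DMF, rt
Reagents that add atoms: chlorotriisopropylsilane, CC(C)[Si](Cl)(C(C)C)C(C)C
Why: Phenol silylation; the bulky, poorly coordinating OTIPS group shields its two ortho positions so that the next metalation should occur only between the two OMOM groups.

Step 3
Reactants: 3 [3,5-bis(methoxymethoxy)phenoxy]triisopropylsilane
Product: 5 3,5-bis(methoxymethoxy)-4-(3-methylbut-2-en-1-yl)phenol, via prenylated TIPS ether 4 (not isolated)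
Conditions: n-BuLi, THF, 0 °C; CuI (10 mol %), prenyl bromide, −78 to 0 °C; then TBAF, rt; aq. NH4Cl
Reagents that add atoms: 1-bromo-3-methylbut-2-ene (prenyl bromide), CC(C)=CCBr
Why: Directed ortho-metalation at the C–H flanked by two chelating OMOM groups, copper-catalysed SN2 allylation of the aryllithium at the primary carbon of prenyl bromide, then fluoride cleavage of the aryl silyl ether in the same flask.

Step 4
Reactants: 5 3,5-bis(methoxymethoxy)-4-(3-methylbut-2-en-1-yl)phenol
Product: 6 2-bromo-3,5-bis(methoxymethoxy)-4-(3-methylbut-2-en-1-yl)phenol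
Conditions: NBS (1.0 equiv), CH2Cl2, −78 °C
Reagents that add atoms: N-bromosuccinimide, O=C1CCC(=O)N1Br
Why: Electrophilic aromatic bromination of a phloroglucinol-type phenol, expected to be much faster than attack on the trisubstituted alkene at −78 °C; the para position is blocked and the two ortho positions are equivalent by symmetry, so only one monobromide can form.

Step 5
Reactants: 6 2-bromo-3,5-bis(methoxymethoxy)-4-(3-methylbut-2-en-1-yl)phenol
Product: 9 3,5-bis(methoxymethoxy)-4-(3-methylbut-2-en-1-yl)-2-(trimethylsilyl)phenyl trifluoromethanesulfonate, via O-trimethylsilyl ether 7 (not isolated), via lithium 2-silylphenoxide 8 (not isolated)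
Conditions: HMDS, THF, 65 °C, then evaporation; n-BuLi, THF, −100 to −78 °C; Tf2O, −100 to −78 °C; aq. NaHCO3
Reagents that add atoms: hexamethyldisilazane, C[Si](C)(C)N[Si](C)(C)C; trifluoromethanesulfonic anhydride, O=S(=O)(OS(=O)(=O)C(F)(F)F)C(F)(F)F
Why: O-silylation, bromine–lithium exchange (faster than any deprotonation of the prenyl CH2) and 1,3 O-to-C silyl shift (retro-Brook rearrangement) give the 2-silylphenoxide, which Tf2O traps; this is the standard route to 2-(trimethylsilyl)aryl triflates as aryne precursors.

Step 6
Reactants: 10 methyl vanillate (methyl 4-hydroxy-3-methoxybenzoate)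
Product: 11 methyl 3-methoxy-4-(methoxymethoxy)benzoate
Conditions: MOMCl, i-Pr2NEt, CH2Cl2, 0 °C to rt
Reagents that add atoms: chloromethyl methyl ether, COCCl
Why: Phenol protection as the MOM ether (stable to base, fluoride and organolithiums), so that no phenoxide can compete for the aryne in the key step.

Step 7
Reactants: 11 methyl 3-methoxy-4-(methoxymethoxy)benzoate; 12 N-methoxy-N-methylacetamide
Product: 13 N-methoxy-3-[3-methoxy-4-(methoxymethoxy)phenyl]-N-methyl-3-oxopropanamide
Conditions: 12 (2.2 equiv), LiN(i-Pr)2 (2.2 equiv), THF, −78 °C; then 11, −78 to −40 °C; aq. NH4Cl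
Reagents that add atoms: none
Why: Crossed Claisen condensation of the lithium enolate of the Weinreb acetamide with a non-enolisable aryl ester; the second equivalent of enolate deprotonates the β-keto amide and drives the reaction.

Step 8
Reactants: 13 N-methoxy-3-[3-methoxy-4-(methoxymethoxy)phenyl]-N-methyl-3-oxopropanamide
Product: 14 (3S)-3-hydroxy-N-methoxy-3-[3-methoxy-4-(methoxymethoxy)phenyl]-N-methylpropanamide
Conditions: RuCl[(S,S)-TsDPEN](p-cymene) (1 mol %), HCO2H/Et3N (5:2), CH2Cl2, 30 °C
Reagents that add atoms: none
Why: Noyori–Ikariya asymmetric transfer hydrogenation of an aryl ketone through the Ru–H/N–H six-membered transition state with the aryl group held by a CH–π contact to the p-cymene ligand; the (S,S)-ligand should give the (S)-carbinol (same sense as acetophenone to (S)-1-phenylethanol), which sets the C2 stereocentre of the target.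

Step 9
Reactants: 14 (3S)-3-hydroxy-N-methoxy-3-[3-methoxy-4-(methoxymethoxy)phenyl]-N-methylpropanamide
Product: 15 (3S)-N-methoxy-3-[3-methoxy-4-(methoxymethoxy)phenyl]-N-methyl-3-[(trimethylsilyl)oxy]propanamide
Conditions: TMSCl, imidazole, CH2Cl2, 0 °C; filtration through basic alumina, used directly
Reagents that add atoms: chlorotrimethylsilane, C[Si](C)(C)Cl
Why: Silylation of the secondary alcohol without touching the stereocentre; the TMS ether serves as a proton-free, fluoride-releasable alkoxide for the key step.

Step 10
Reactants: 9 3,5-bis(methoxymethoxy)-4-(3-methylbut-2-en-1-yl)-2-(trimethylsilyl)phenyl trifluoromethanesulfonate; 15 (3S)-N-methoxy-3-[3-methoxy-4-(methoxymethoxy)phenyl]-N-methyl-3-[(trimethylsilyl)oxy]propanamide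
Product: 18 (2S)-5,7-bis(methoxymethoxy)-2-[3-methoxy-4-(methoxymethoxy)phenyl]-6-(3-methylbut-2-en-1-yl)-2,3-dihydro-4H-chromen-4-one, via aryne 16 (not isolated), via cesium hemiaminal alkoxide 17 (not isolated)
Conditions: CsF (3 equiv), 18-crown-6 (3 equiv), 15 (1.3 equiv), THF, 0 °C to rt, 9 added slowly by syringe pump; then AcOH, 0 °C
Reagents that add atoms: none
Why: Proposed new method: fluoride cleaves the O–SiMe3 bond of 15 to a cesium alkoxide (no O–H proton in the flask) and, by attack on the C–SiMe3 group of 9 with loss of triflate, releases aryne 16; the alkoxide oxygen adds to the aryne carbon that becomes C8a, and the aryl anion left on C4a attacks the Weinreb amide carbonyl, closing ring C by a 6-exo-trig acyl addition to the tetrahedral adduct 17, which gives the ketone only on the acetic acid quench. The closest known reaction type is the aryne annulation of salicylates and 2-aminobenzoates to xanthones and acridones (heteroatom arylation followed by intramolecular acyl capture of the aryl anion), here moved from a phenoxide on an sp2 tether to a secondary alkoxide on an sp3 tether and from an ester to a Weinreb amide. The regioselectivity the step needs is secured by the groups beside the triple bond: one aryne carbon has the OMOM-bearing C5 as neighbour and the other only C8–H, so the inductively withdrawing, shielding alkoxy group sends the nucleophile to the remote carbon (C8a) and leaves the charge next to oxygen (C4a), as is the rule for 3-alkoxyarynes. No stereocentre of the target is created here: C2 comes from 14, its C–O bond is not broken (retention), and holding C4 as the hemiaminal alkoxide until the quench keeps an enolisable ketone away from the basic medium, so ring opening by retro-oxa-Michael reaction and racemisation should be avoided; the C4 centre of 17 is transient. Acyl capture must outrun protonation of the aryl anion, which the proton-free silyl ether, THF as solvent and slow addition of 9 should ensure.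

Step 11
Reactants: 18 (2S)-5,7-bis(methoxymethoxy)-2-[3-methoxy-4-(methoxymethoxy)phenyl]-6-(3-methylbut-2-en-1-yl)-2,3-dihydro-4H-chromen-4-one
Product: 19 (2S)-5,7-dihydroxy-2-(4-hydroxy-3-methoxyphenyl)-6-(3-methylbut-2-en-1-yl)-2,3-dihydro-4H-chromen-4-one
Conditions: HCl (3 M aq.)/MeOH 1:10, 40 °C
Reagents that add atoms: none
Why: Acid-catalysed acetal methanolysis of three aryl MOM ethers under mild conditions chosen to spare the prenyl group flanked by two phenols; the flavanone C2 centre should be stable to acid, since its racemisation is a base-mediated ring opening.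

**Compound list**
1 | phloroglucinol (benzene-1,3,5-triol) | Oc1cc(O)cc(O)c1 | starting material
2 | 3,5-bis(methoxymethoxy)phenol | COCOc1cc(O)cc(OCOC)c1 | intermediate
3 | [3,5-bis(methoxymethoxy)phenoxy]triisopropylsilane | COCOc1cc(O[Si](C(C)C)(C(C)C)C(C)C)cc(OCOC)c1 | intermediate
4 | [3,5-bis(methoxymethoxy)-4-(3-methylbut-2-en-1-yl)phenoxy]triisopropylsilane | COCOc1cc(O[Si](C(C)C)(C(C)C)C(C)C)cc(OCOC)c1CC=C(C)C | intermediate (not isolated)
5 | 3,5-bis(methoxymethoxy)-4-(3-methylbut-2-en-1-yl)phenol | COCOc1cc(O)cc(OCOC)c1CC=C(C)C | intermediate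
6 | 2-bromo-3,5-bis(methoxymethoxy)-4-(3-methylbut-2-en-1-yl)phenol | COCOc1cc(O)c(Br)c(OCOC)c1CC=C(C)C | intermediate
7 | [2-bromo-3,5-bis(methoxymethoxy)-4-(3-methylbut-2-en-1-yl)phenoxy]trimethylsilane | COCOc1cc(O[Si](C)(C)C)c(Br)c(OCOC)c1CC=C(C)C | intermediate (not isolated)
8 | lithium 3,5-bis(methoxymethoxy)-4-(3-methylbut-2-en-1-yl)-2-(trimethylsilyl)phenoxide | COCOc1cc([O-])c([Si](C)(C)C)c(OCOC)c1CC=C(C)C.[Li+] | intermediate (not isolated)
9 | 3,5-bis(methoxymethoxy)-4-(3-methylbut-2-en-1-yl)-2-(trimethylsilyl)phenyl trifluoromethanesulfonate | COCOc1cc(OS(=O)(=O)C(F)(F)F)c([Si](C)(C)C)c(OCOC)c1CC=C(C)C | intermediate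
10 | methyl vanillate (methyl 4-hydroxy-3-methoxybenzoate) | COC(=O)c1ccc(O)c(OC)c1 | starting material
11 | methyl 3-methoxy-4-(methoxymethoxy)benzoate | COCOc1ccc(C(=O)OC)cc1OC | intermediate
12 | N-methoxy-N-methylacetamide | CC(=O)N(C)OC | starting material
13 | N-methoxy-3-[3-methoxy-4-(methoxymethoxy)phenyl]-N-methyl-3-oxopropanamide | COCOc1ccc(C(=O)CC(=O)N(C)OC)cc1OC | intermediate
14 | (3S)-3-hydroxy-N-methoxy-3-[3-methoxy-4-(methoxymethoxy)phenyl]-N-methylpropanamide | COCOc1ccc([C@@H](O)CC(=O)N(C)OC)cc1OC | intermediate
15 | (3S)-N-methoxy-3-[3-methoxy-4-(methoxymethoxy)phenyl]-N-methyl-3-[(trimethylsilyl)oxy]propanamide | COCOc1ccc([C@@H](O[Si](C)(C)C)CC(=O)N(C)OC)cc1OC | intermediate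
16 | 3,5-bis(methoxymethoxy)-4-(3-methylbut-2-en-1-yl)benzyne (1,2-didehydrobenzene) | COCOC1=CC#CC(OCOC)=C1CC=C(C)C | intermediate (not isolated)
17 | cesium (2S)-4-[methoxy(methyl)amino]-5,7-bis(methoxymethoxy)-2-[3-methoxy-4-(methoxymethoxy)phenyl]-6-(3-methylbut-2-en-1-yl)chroman-4-olate (C4 configuration undefined) | COCOc1ccc([C@@H]2CC([O-])(N(C)OC)c3c(cc(OCOC)c(CC=C(C)C)c3OCOC)O2)cc1OC.[Cs+] | intermediate (not isolated)
18 | (2S)-5,7-bis(methoxymethoxy)-2-[3-methoxy-4-(methoxymethoxy)phenyl]-6-(3-methylbut-2-en-1-yl)-2,3-dihydro-4H-chromen-4-one | COCOc1ccc([C@@H]2CC(=O)c3c(cc(OCOC)c(CC=C(C)C)c3OCOC)O2)cc1OC | intermediate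
19 | (2S)-5,7-dihydroxy-2-(4-hydroxy-3-methoxyphenyl)-6-(3-methylbut-2-en-1-yl)-2,3-dihydro-4H-chromen-4-one | COc1cc([C@@H]2CC(=O)c3c(cc(O)c(CC=C(C)C)c3O)O2)ccc1O | target

**Step count and risks**
Total steps: 11. Longest linear sequence: 7 steps (steps 1–5, 10, 11); the other branch (steps 6–9) joins at step 10.

Steps most likely to fail:

1. Step 10 (proposed new method). The aryl anion may be protonated before acyl capture, so that only the O-aryl ether forms; the hindered secondary alkoxide may add poorly to the aryne; or the tetrahedral adduct may collapse in the basic flask, exposing the ketone to ring opening and loss of configuration. The fallback uses known chemistry, sets out from 13 and 6 and comes back at 18. Compound 13 is reduced with RuCl[(R,R)-TsDPEN](p-cymene) and HCO2H/Et3N to the (3R)-hydroxy Weinreb amide F1. Compound 6 is treated with n-BuLi (2 equiv, THF, −78 °C; O–H deprotonation, then bromine–lithium exchange), and the resulting C,O-dilithio species is added to the lithium alkoxide of F1 (from LiN(SiMe3)2, 1 equiv); aqueous work-up should give the 2-hydroxyaryl β-hydroxy ketone F2. Mitsunobu cyclisation of F2 (PPh3, DIAD, THF, 0 °C) closes O1–C2 with inversion, (R) to (S), and gives 18. Here C4–C4a is made by aryllithium addition to a Weinreb amide and ring C is closed last at the stereocentre.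

2. Step 4. Bromination may go to the prenyl double bond or give ring dibromination. The fallback sets out from 5 and comes back at 9, with no electrophilic halogen. Compound 5 is carbamoylated (ClC(O)NEt2, NaH, THF) to the aryl N,N-diethylcarbamate F3. Carbamate-directed ortho-lithiation (s-BuLi, TMEDA, THF, −78 °C; both ortho positions are equivalent) and TMSCl give the ortho-silyl carbamate F4. Reductive cleavage with Cp2Zr(H)Cl (THF, rt) gives the 2-silylphenol F5, and triflation (Tf2O, pyridine, CH2Cl2, 0 °C) gives 9.

3. Step 7. The Weinreb acetamide enolate may decompose (loss of formaldehyde), or attack on the electron-rich ester may be sluggish. The fallback sets out from 11 and comes back at 13. Claisen condensation of 11 with the lithium enolate of tert-butyl acetate (LiN(i-Pr)2, THF, −78 to 0 °C) gives the tert-butyl β-keto ester F6. Heating F6 with N,O-dimethylhydroxylamine (hydrochloride plus Et3N, toluene, 110 °C, sealed tube) exchanges the ester for the amide through the acylketene and gives 13.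

Further compounds
F1 | step 10 | (3R)-3-hydroxy-N-methoxy-3-[3-methoxy-4-(methoxymethoxy)phenyl]-N-methylpropanamide | COCOc1ccc([C@H](O)CC(=O)N(C)OC)cc1OC
F2 | step 10 | (3R)-3-hydroxy-1-[6-hydroxy-2,4-bis(methoxymethoxy)-3-(3-methylbut-2-en-1-yl)phenyl]-3-[3-methoxy-4-(methoxymethoxy)phenyl]propan-1-one | COCOc1ccc([C@H](O)CC(=O)c2c(O)cc(OCOC)c(CC=C(C)C)c2OCOC)cc1OC
F3 | step 4 | 3,5-bis(methoxymethoxy)-4-(3-methylbut-2-en-1-yl)phenyl N,N-diethylcarbamate | CCN(CC)C(=O)Oc1cc(OCOC)c(CC=C(C)C)c(OCOC)c1
F4 | step 4 | 3,5-bis(methoxymethoxy)-4-(3-methylbut-2-en-1-yl)-2-(trimethylsilyl)phenyl N,N-diethylcarbamate | CCN(CC)C(=O)Oc1cc(OCOC)c(CC=C(C)C)c(OCOC)c1[Si](C)(C)C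
F5 | step 4 | 3,5-bis(methoxymethoxy)-4-(3-methylbut-2-en-1-yl)-2-(trimethylsilyl)phenol | COCOc1cc(O)c([Si](C)(C)C)c(OCOC)c1CC=C(C)C
F6 | step 7 | tert-butyl 3-[3-methoxy-4-(methoxymethoxy)phenyl]-3-oxopropanoate | COCOc1ccc(C(=O)CC(=O)OC(C)(C)C)cc1OC
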